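**Plan**

1. Retrosynthesis: the C5 O–methyl bond is cut last; ring C is then cut at C2–C3 and C4–C4a together (formal [4+2] of a ring A–O1=C2 oxocarbenium ion with a two-carbon ketene acetal, C3–C4); then O1–C2 (phenoxide plus α-chloro ester of the ring B aldehyde); then the C6–prenyl bond (directed metalation).
2. Forward: the symmetrical ring A phenol (3,5-dimethoxy-4-prenylphenol) is made first and joined through O1 to the aldehyde carbon of 3,4,5-trimethoxybenzaldehyde (the future C2) as an O-aryl O-pivaloyl acetal. Ring C then closes in one cationic event, and the 5-OMe is cleaved last.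
3. Enabling feature: C2 sits at acetal level between O1 and ring B, so loss of pivalate gives the O-aryl oxocarbenium ion O1=C2. Together with the C8a=C4a bond of the phloroglucinol-type ring A this is a cationic 2-oxadiene, and C4a is ortho to O1 and flanked by a methoxy group.
4. Helpers: the pivalate (nucleofuge, leaves in the key step), the diethyl ketal at C4 (hydrolysed in the work-up), the TIPS ether (keeps metalation away from its ortho carbons), and the mirror symmetry of ring A (its two ortho carbons are equivalent), which is broken only at the end by chelation between C4=O and the 5-OMe.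
5. Stereochemistry: the single stereocentre C2 (S) is set in the key step by a chiral squaramide-bound triflate counter-ion (attack on the Si face of C2); no later step exposes it to base.

Key step: step 6

Remark: the sense of induction of the squaramide catalyst on an acyclic O-aryl oxocarbenium ion cannot be taken from precedent, so the catalyst antipode that directs the nucleophile to the Si face of C2 is assumed to be the one used; 8 and 10 are used as racemates because C2 passes through a planar cation.

**Route**

Step 1
Reactants: 1 3,5-dimethoxyphenol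
Product: 2 (3,5-dimethoxyphenoxy)tri(propan-2-yl)silane
Conditions: i-Pr3SiCl, imidazole, DMF, rt
Reagents that add atoms: chlorotri(propan-2-yl)silane (TIPSCl), CC(C)[Si](Cl)(C(C)C)C(C)C
Why: standard silylation of a phenol; the bulky, weakly coordinating TIPS ether should survive n-BuLi and screen its two ortho carbons in step 2.

Step 2
Reactants: 2 (3,5-dimethoxyphenoxy)tri(propan-2-yl)silane; 3 1-bromo-3-methylbut-2-ene (prenyl bromide)
Product: 5 [3,5-dimethoxy-4-(3-methylbut-2-en-1-yl)phenoxy]tri(propan-2-yl)silane, via aryllithium 4 (not isolated)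
Conditions: n-BuLi, TMEDA, THF, 0 °C to rt; then CuBr·SMe2 (10 mol %), 3, −78 °C to rt
Reagents that add atoms: n-butyllithium, [Li]CCCC (lithium stays only in 4)
Why: directed ortho-metalation at the carbon between the two methoxy groups (cooperative coordination and induction), followed by copper-catalysed SN2 allylation of the aryllithium at the primary carbon of prenyl bromide.

Step 3
Reactants: 5 [3,5-dimethoxy-4-(3-methylbut-2-en-1-yl)phenoxy]tri(propan-2-yl)silane
Product: 6 3,5-dimethoxy-4-(3-methylbut-2-en-1-yl)phenol
Conditions: Bu4NF, AcOH, THF, 0 °C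
Reagents that add atoms: none
Why: fluoride cleavage of the aryl silyl ether, buffered with acetic acid so that the phenol is released directly.

Step 4
Reactants: 7 3,4,5-trimethoxybenzaldehyde
Product: 8 chloro(3,4,5-trimethoxyphenyl)methyl 2,2-dimethylpropanoate (racemic)
Conditions: t-BuCOCl, ZnCl2 (2 mol %), CH2Cl2, 0 °C to rt; filtered, evaporated, used crude
Reagents that add atoms: pivaloyl chloride, CC(C)(C)C(Cl)=O
Why: Lewis-acid-catalysed addition of an acyl chloride across an aldehyde C=O (α-chloroalkyl ester formation), in which all atoms of both partners are kept.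

Step 5
Reactants: 6 3,5-dimethoxy-4-(3-methylbut-2-en-1-yl)phenol; 8 chloro(3,4,5-trimethoxyphenyl)methyl 2,2-dimethylpropanoate
Product: 10 [3,5-dimethoxy-4-(3-methylbut-2-en-1-yl)phenoxy](3,4,5-trimethoxyphenyl)methyl 2,2-dimethylpropanoate (racemic), via sodium phenolate 9 (not isolated)
Conditions: NaH, THF, 0 °C; then 8, −40 to 0 °C; aq. NaHCO3 work-up, Et3N-deactivated silica
Reagents that add atoms: sodium hydride, [Na+].[H-] (sodium stays only in 9)
Why: O-alkylation of a phenoxide by an α-chloroalkyl ester, as in the synthesis of acyloxyalkyl aryl ethers; the acyloxy-stabilised benzylic carbon should be taken at the hard oxygen, and the hindered pivaloyl carbonyl should resist acyl transfer.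

Step 6
Reactants: 10 [3,5-dimethoxy-4-(3-methylbut-2-en-1-yl)phenoxy](3,4,5-trimethoxyphenyl)methyl 2,2-dimethylpropanoate; 11 1,1-diethoxyethene
Product: 13 (2S)-5,7-dimethoxy-6-(3-methylbut-2-en-1-yl)-2-(3,4,5-trimethoxyphenyl)-2,3-dihydro-4H-chromen-4-one, via diethyl ketal 12 (not isolated)
Conditions: chiral squaramide hydrogen-bond donor (tert-leucine 2-arylpyrrolidine amide type, 12 mol %), Me3SiOTf (10 mol %), 11 (2.2 equiv, syringe pump), t-BuOMe/toluene, −78 °C; Et3N; then 10% aq. citric acid, THF, 0 °C
Reagents that add atoms: water, O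
Why: Proposed new method: Me3SiOTf bound by the squaramide silylates the pivalate carbonyl of racemic 10 (far more basic than the aryl oxygen, so only pivalate leaves) and gives the planar O-aryl oxocarbenium ion O1=C2 as a contact ion pair with the chiral squaramide-triflate anion; the CH2 terminus of 11 then adds to C2 (C2–C3 bond) and the diethoxycarbenium ion so formed at C4 is taken by C4a of ring A (C4–C4a bond), which amounts to a stepwise cationic [4+2] between the 2-oxadiene O1=C2/C8a=C4a and the ketene acetal. The closest known reaction types are the SnCl4-promoted oxa-Povarov reaction of aryl oxocarbenium ions with alkenes (racemic), the chiral urea and strong acid co-catalysed Povarov reaction, and squaramide/silyl triflate-catalysed enantioselective additions of silyl ketene acetals to aryl oxocarbenium ions; a dialkyl ketene acetal is used here because its adduct cation has no silyl group to shed and can therefore only go on to ring closure. Ring C closes by a Friedel–Crafts attack that is 6-exo-trig at the C4 carbenium carbon, with the C8a=C4a bond of ring A inside the new six-membered ring. The one new stereocentre, C2, is fixed in the first bond formation by the chiral anion, which has to direct 11 to the Si face of C2 to give the 2S product. The step needs ionisation at pivalate and not at the aryloxy group (secured by the acylal), ring closure at the right carbon (the two ortho carbons of ring A are equivalent by its mirror plane, each activated by O1 and by an ortho and a para methoxy group, while the ring is deactivated as long as O1 carries the positive charge), and ring closure ahead of chain growth on a second ketene acetal (slow addition of 11). Turnover should follow from transfer of the proton lost on rearomatisation to the second equivalent of 11, whose cation takes pivalate from the next molecule of 10.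

Step 7
Reactants: 13 (2S)-5,7-dimethoxy-6-(3-methylbut-2-en-1-yl)-2-(3,4,5-trimethoxyphenyl)-2,3-dihydro-4H-chromen-4-one
Product: 15 artoflavanone, (2S)-5-hydroxy-7-methoxy-6-(3-methylbut-2-en-1-yl)-2-(3,4,5-trimethoxyphenyl)-2,3-dihydro-4H-chromen-4-one, via dichloroboryl ether 14 (not isolated)
Conditions: BCl3 (1.2 equiv), CH2Cl2, −78 to −40 °C; cold sat. aq. NaHCO3
Reagents that add atoms: boron trichloride, ClB(Cl)Cl (boron and chlorine stay only in 14)
Why: chelation-controlled demethylation of the methoxy group peri to the C4 carbonyl (boron bridges C4=O and O5, chloride takes the methyl group as chloromethane), a standard entry to 5-hydroxyflavanones that at low temperature should leave the other four methoxy groups, the prenyl group and C2 untouched.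

**Compound list**

1 | 3,5-dimethoxyphenol | COc1cc(O)cc(OC)c1 | starting material
2 | (3,5-dimethoxyphenoxy)tri(propan-2-yl)silane | COc1cc(O[Si](C(C)C)(C(C)C)C(C)C)cc(OC)c1 | intermediate
3 | 1-bromo-3-methylbut-2-ene (prenyl bromide) | CC(C)=CCBr | starting material
4 | {2,6-dimethoxy-4-[tri(propan-2-yl)silyloxy]phenyl}lithium (not isolated) | [Li]c1c(OC)cc(O[Si](C(C)C)(C(C)C)C(C)C)cc1OC | intermediate
5 | [3,5-dimethoxy-4-(3-methylbut-2-en-1-yl)phenoxy]tri(propan-2-yl)silane | COc1cc(O[Si](C(C)C)(C(C)C)C(C)C)cc(OC)c1CC=C(C)C | intermediate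
6 | 3,5-dimethoxy-4-(3-methylbut-2-en-1-yl)phenol | COc1cc(O)cc(OC)c1CC=C(C)C | intermediate
7 | 3,4,5-trimethoxybenzaldehyde | COc1cc(C=O)cc(OC)c1OC | starting material
8 | chloro(3,4,5-trimethoxyphenyl)methyl 2,2-dimethylpropanoate (racemic) | COc1cc(C(Cl)OC(=O)C(C)(C)C)cc(OC)c1OC | intermediate
9 | sodium 3,5-dimethoxy-4-(3-methylbut-2-en-1-yl)phenolate (not isolated) | [Na+].[O-]c1cc(OC)c(CC=C(C)C)c(OC)c1 | intermediate
10 | [3,5-dimethoxy-4-(3-methylbut-2-en-1-yl)phenoxy](3,4,5-trimethoxyphenyl)methyl 2,2-dimethylpropanoate (racemic) | COc1cc(OC(OC(=O)C(C)(C)C)c2cc(OC)c(OC)c(OC)c2)cc(OC)c1CC=C(C)C | intermediate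
11 | 1,1-diethoxyethene (ketene diethyl acetal) | C=C(OCC)OCC | starting material
12 | (2S)-4,4-diethoxy-5,7-dimethoxy-6-(3-methylbut-2-en-1-yl)-2-(3,4,5-trimethoxyphenyl)-3,4-dihydro-2H-chromene (not isolated) | COc1cc2c(c(OC)c1CC=C(C)C)C(OCC)(OCC)C[C@@H](c1cc(OC)c(OC)c(OC)c1)O2 | intermediate
13 | (2S)-5,7-dimethoxy-6-(3-methylbut-2-en-1-yl)-2-(3,4,5-trimethoxyphenyl)-2,3-dihydro-4H-chromen-4-one | COc1cc2c(c(OC)c1CC=C(C)C)C(=O)C[C@@H](c1cc(OC)c(OC)c(OC)c1)O2 | intermediate
14 | (2S)-5-[(dichloroboranyl)oxy]-7-methoxy-6-(3-methylbut-2-en-1-yl)-2-(3,4,5-trimethoxyphenyl)-2,3-dihydro-4H-chromen-4-one (boron chelated by the C4 carbonyl oxygen; not isolated) | COc1cc2c(c(OB(Cl)Cl)c1CC=C(C)C)C(=O)C[C@@H](c1cc(OC)c(OC)c(OC)c1)O2 | intermediate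
15 | artoflavanone, (2S)-5-hydroxy-7-methoxy-6-(3-methylbut-2-en-1-yl)-2-(3,4,5-trimethoxyphenyl)-2,3-dihydro-4H-chromen-4-one | COc1cc2c(c(O)c1CC=C(C)C)C(=O)C[C@@H](c1cc(OC)c(OC)c(OC)c1)O2 | target

**Step count and risks**

Total step count: 7. Longest linear sequence: 6 (steps 1, 2, 3, 5, 6, 7; step 4 is the side branch).

Steps most likely to fail:

1. Step 6 (proposed new method). What may go wrong: chain growth of the ketene acetal on the C4 cation before ring closure; return of the benzylic cation to carbon of another ring A instead of reaction with 11; weak facial discrimination in the ion pair; stalling of turnover if the triflate is held by a stabilised product cation. Fallback (known chemistry, sets out from 6, returns at 13): the stereocentre is made by catalytic asymmetric conjugate arylation of a chromone. Phenol 6 is C-acetylated ortho to the hydroxyl group (Ac2O, BF3·OEt2, CH2Cl2, 0 °C to rt, then aqueous methanol to break the boron chelate) to give 1-[6-hydroxy-2,4-dimethoxy-3-(3-methylbut-2-en-1-yl)phenyl]ethan-1-one F1. Condensation with N,N-dimethylformamide dimethyl acetal (toluene, 100 °C) gives (2E)-3-(dimethylamino)-1-[6-hydroxy-2,4-dimethoxy-3-(3-methylbut-2-en-1-yl)phenyl]prop-2-en-1-one F2, which should close with dilute HCl in CH2Cl2 to 5,7-dimethoxy-6-(3-methylbut-2-en-1-yl)-4H-chromen-4-one F3. Pd(OCOCF3)2 (divalent palladium, 5 mol %) with the t-BuPyOx ligand antipode that gives the 2S product, NH4PF6 and water in 1,2-dichloroethane at 60 °C should then add 3,4,5-trimethoxyphenylboronic acid (OB(O)c1cc(OC)c(OC)c(OC)c1) to C2 of F3 and give 13.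

2. Step 5. What may go wrong: alkylation of the ambident phenoxide at an ortho carbon instead of oxygen; acyl transfer from the chloro ester to the phenoxide; hydrolytic loss of the acylal during isolation. Fallback (sets out from 7 and from phenolate 9, returns at 13): the acyloxy nucleofuge is replaced by a methoxy group, which gives a base-stable mixed acetal. Aldehyde 7 is converted with HC(OMe)3 and catalytic TsOH in methanol into 5-(dimethoxymethyl)-1,2,3-trimethoxybenzene F4. Acetyl chloride (neat, trace ZnCl2) should turn F4 into 5-[chloro(methoxy)methyl]-1,2,3-trimethoxybenzene F5, which is added to phenolate 9 in THF to give 5-{[3,5-dimethoxy-4-(3-methylbut-2-en-1-yl)phenoxy](methoxy)methyl}-1,2,3-trimethoxybenzene F6. F6 is then taken through the conditions of step 6, where the silyl triflate should remove the methoxy group as Me3SiOMe and give the same ion pair, so that the route is rejoined at 13.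

3. Step 7. What may go wrong: acid-mediated ring closure of the freed 5-hydroxyl group onto the prenyl double bond; further demethylation at the central methoxy group of ring B; erosion of C2 by Lewis-acid-assisted opening of ring C. Fallback (sets out from 2, returns at 15): the prenyl group is carried as an allyl group, which is much less prone to cationic ring closure, and is completed only after the demethylation. Aryllithium 4 from 2 is quenched with allyl bromide (CuBr·SMe2, THF) to give [3,5-dimethoxy-4-(prop-2-en-1-yl)phenoxy]tri(propan-2-yl)silane F7, and the conditions of step 3 give 3,5-dimethoxy-4-(prop-2-en-1-yl)phenol F8. The conditions of step 5 with 8 give [3,5-dimethoxy-4-(prop-2-en-1-yl)phenoxy](3,4,5-trimethoxyphenyl)methyl 2,2-dimethylpropanoate F9, and the conditions of step 6 give (2S)-5,7-dimethoxy-6-(prop-2-en-1-yl)-2-(3,4,5-trimethoxyphenyl)-2,3-dihydro-4H-chromen-4-one F10. BCl3 as in step 7 gives (2S)-5-hydroxy-7-methoxy-6-(prop-2-en-1-yl)-2-(3,4,5-trimethoxyphenyl)-2,3-dihydro-4H-chromen-4-one F11. Olefin cross-metathesis of F11 with excess 2-methylbut-2-ene (second-generation Grubbs catalyst, CH2Cl2, 40 °C) should then give 15.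

**Further compounds**

F1 | step 6 | 1-[6-hydroxy-2,4-dimethoxy-3-(3-methylbut-2-en-1-yl)phenyl]ethan-1-one | CC(=O)c1c(O)cc(OC)c(CC=C(C)C)c1OC
F2 | step 6 | (2E)-3-(dimethylamino)-1-[6-hydroxy-2,4-dimethoxy-3-(3-methylbut-2-en-1-yl)phenyl]prop-2-en-1-one | CN(C)/C=C/C(=O)c1c(O)cc(OC)c(CC=C(C)C)c1OC
F3 | step 6 | 5,7-dimethoxy-6-(3-methylbut-2-en-1-yl)-4H-chromen-4-one | COc1cc2occc(=O)c2c(OC)c1CC=C(C)C
F4 | step 5 | 5-(dimethoxymethyl)-1,2,3-trimethoxybenzene | COC(OC)c1cc(OC)c(OC)c(OC)c1
F5 | step 5 | 5-[chloro(methoxy)methyl]-1,2,3-trimethoxybenzene (racemic) | COC(Cl)c1cc(OC)c(OC)c(OC)c1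
F6 | step 5 | 5-{[3,5-dimethoxy-4-(3-methylbut-2-en-1-yl)phenoxy](methoxy)methyl}-1,2,3-trimethoxybenzene (racemic) | COC(Oc1cc(OC)c(CC=C(C)C)c(OC)c1)c1cc(OC)c(OC)c(OC)c1
F7 | step 7 | [3,5-dimethoxy-4-(prop-2-en-1-yl)phenoxy]tri(propan-2-yl)silane | COc1cc(O[Si](C(C)C)(C(C)C)C(C)C)cc(OC)c1CC=C
F8 | step 7 | 3,5-dimethoxy-4-(prop-2-en-1-yl)phenol | COc1cc(O)cc(OC)c1CC=C
F9 | step 7 | [3,5-dimethoxy-4-(prop-2-en-1-yl)phenoxy](3,4,5-trimethoxyphenyl)methyl 2,2-dimethylpropanoate (racemic) | COc1cc(OC(OC(=O)C(C)(C)C)c2cc(OC)c(OC)c(OC)c2)cc(OC)c1CC=C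
F10 | step 7 | (2S)-5,7-dimethoxy-6-(prop-2-en-1-yl)-2-(3,4,5-trimethoxyphenyl)-2,3-dihydro-4H-chromen-4-one | COc1cc2c(c(OC)c1CC=C)C(=O)C[C@@H](c1cc(OC)c(OC)c(OC)c1)O2
F11 | step 7 | (2S)-5-hydroxy-7-methoxy-6-(prop-2-en-1-yl)-2-(3,4,5-trimethoxyphenyl)-2,3-dihydro-4H-chromen-4-one | COc1cc2c(c(O)c1CC=C)C(=O)C[C@@H](c1cc(OC)c(OC)c(OC)c1)O2
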